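**Retrosynthetic overview**
1. Target ⇒ C11–O bond, made last: the methyl(dienonyl)ketene of 3β-acetoxy-8-oxoeremophila-6,9-dien-12-oic acid plus 3-chlorobenzoyl (R)-2-methylbutanoyl peroxide (from the chiral acid and mCPBA) under a chiral isothiourea; this sets C11 and frees the acid.
2. Dienone acid ⇒ 7-iodo dienone + zinc enolate of tert-butyl 2-bromopropanoate (Pd coupling); iodo dienone ⇒ 3β-acetoxy enone (DDQ, then α-iodination).
3. 3β-Acetoxy enone ⇒ eremophil-9-ene-3,8-dione by equatorial hydride delivery at C3 and acetylation.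
4. Dione ⇒ Robinson annulation of (2R,3R)-4,4-dimethoxy-2,3-dimethylcyclohexanone with methyl vinyl ketone (C5 set anti to the C4 methyl).
5. That ketone ⇒ p-benzoquinone monoketal by Cu-catalysed asymmetric conjugate methylation (sets C4), α′-methylation and hydrogenation. Ring order: ring A is the bought six-membered ring; ring B is closed in the Robinson annulation.

Assumption: (R)-2-methylbutanoic acid, 3-chloroperoxybenzoic acid and 4,4-dimethoxycyclohexa-2,5-dien-1-one are bought as such (the last is also one step from 4-methoxyphenol).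
Naming: bicyclic compounds also carry eremophilane names (ring A = C1–C5 and C10, ring B = C5–C10, C14 on C5, C15 on C4, C11–C13 on C7; β = face of the C5 methyl). The target is the (3S,4R,5R,11R,2′R) isomer with 3-OAc, 4-Me and 5-Me all cis.

**Route**

Step 1
Reactants: 1 4,4-dimethoxycyclohexa-2,5-dien-1-one
Product: 3 (5R)-4,4-dimethoxy-5-methylcyclohex-2-en-1-one, via methylzinc dienolate 2 (not isolated)
Conditions: Me2Zn (1.5 equiv), Cu(OTf)2 (2 mol %), (S,R,R)-phosphoramidite from (S)-BINOL and bis[(R)-1-phenylethyl]amine (4 mol %), toluene, −25 °C; AcOH (2.5 equiv), −25 °C, then pH 7 buffer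
Reagents that add atoms: dimethylzinc, C[Zn]C
Why: Copper-catalysed asymmetric conjugate addition (Feringa phosphoramidite system) desymmetrises the two enone arms and sets the future C4 stereocentre, the (S,R,R)-ligand being expected to give 5R by analogy with its facial sense on cyclohex-2-enone; the zinc dienolate is inert to a second addition.

Step 2
Reactants: 3 (5R)-4,4-dimethoxy-5-methylcyclohex-2-en-1-one
Product: 5 (5R,6R)-4,4-dimethoxy-5,6-dimethylcyclohex-2-en-1-one, via lithium dienolate 4 (not isolated)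
Conditions: LiN(i-Pr)2 (1.05 equiv), THF, −78 °C; MeI (1.5 equiv), −78 → −20 °C
Reagents that add atoms: iodomethane, CI
Why: Kinetic enolate alkylation at the only enolisable position (C4 is a ketal carbon, so no γ-deprotonation), methyl entering mainly trans to the C5 methyl; the C6 configuration is erased in step 4.

Step 3
Reactants: 5 (5R,6R)-4,4-dimethoxy-5,6-dimethylcyclohex-2-en-1-one
Product: 6 (2R,3R)-4,4-dimethoxy-2,3-dimethylcyclohexan-1-one
Conditions: H2 (1 atm), Pd/C (5 mol %), EtOAc, 23 °C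
Reagents that add atoms: none
Why: Heterogeneous catalytic hydrogenation of the disubstituted enone C=C; ketal and stereocentres are untouched.

Step 4
Reactants: 6 (2R,3R)-4,4-dimethoxy-2,3-dimethylcyclohexan-1-one; 7 but-3-en-2-one
Product: 10 (4aR,5R)-4a,5-dimethyl-4,4a,7,8-tetrahydronaphthalene-2,6(3H,5H)-dione, via Michael adduct 8 (not isolated), via ketal enone 9 (not isolated)
Conditions: 7 (1.5 equiv), KOH (0.3 equiv), MeOH, 0 → 65 °C; 2 M aq HCl to pH 1, 0 °C, 20 min
Reagents that add atoms: water, O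
Why: Robinson annulation through the more substituted (thermodynamic) enolate, the enone adding anti to the pseudoaxial C3 methyl so that the new quaternary C5 methyl is cis to the C4 methyl, followed by aldol condensation and brief cold ketal hydrolysis (too short for acid enolisation at C4).

Step 5
Reactants: 10 (4aR,5R)-4a,5-dimethyl-4,4a,7,8-tetrahydronaphthalene-2,6(3H,5H)-dione
Product: 12 (1R,2S,8aR)-1,8a-dimethyl-6-oxo-1,2,3,4,6,7,8,8a-octahydronaphthalen-2-yl acetate, via lithium alkoxide 11 (not isolated)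
Conditions: LiBH(s-Bu)3 (1.05 equiv), THF, −78 °C; Ac2O (3 equiv), DMAP (0.2 equiv), −78 → 0 °C
Reagents that add atoms: acetic anhydride, CC(=O)OC(C)=O
Why: Chemo- and diastereoselective hydride reduction with in-flask acylation: the bulky borohydride reduces the saturated C3 ketone faster than the β,β-disubstituted enone and attacks from the equatorial α-face (the axial β-face is blocked by the syn-axial C5 methyl), giving the axial 3β-alkoxide (3S), which is acetylated.

Step 6
Reactants: 12 (1R,2S,8aR)-1,8a-dimethyl-6-oxo-1,2,3,4,6,7,8,8a-octahydronaphthalen-2-yl acetate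
Product: 13 (1R,2S,8aR)-1,8a-dimethyl-6-oxo-1,2,3,4,6,8a-hexahydronaphthalen-2-yl acetate
Conditions: DDQ (1.5 equiv), 1,4-dioxane, 100 °C
Reagents that add atoms: none
Why: DDQ dehydrogenation of the enone at C6–C7 under neutral conditions to the cross-conjugated dienone (the steroid 4-en-3-one → 1,4-dien-3-one analogy); no stereocentre is involved.

Step 7
Reactants: 13 (1R,2S,8aR)-1,8a-dimethyl-6-oxo-1,2,3,4,6,8a-hexahydronaphthalen-2-yl acetate
Product: 14 (1R,2S,8aS)-7-iodo-1,8a-dimethyl-6-oxo-1,2,3,4,6,8a-hexahydronaphthalen-2-yl acetate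
Conditions: iodine (2 equiv), pyridine/CH2Cl2 1:1, 0 → 23 °C, dark
Reagents that add atoms: iodine, [I][I]
Why: Johnson α-iodination of an enone (pyridine adds at the β-CH C6, iodination, elimination); the C9=C10 arm is β,β-disubstituted and does not react (the 8aS label is only a priority change caused by iodine).

Step 8
Reactants: 14 (1R,2S,8aS)-7-iodo-1,8a-dimethyl-6-oxo-1,2,3,4,6,8a-hexahydronaphthalen-2-yl acetate; 15 tert-butyl 2-bromopropanoate
Product: 17 tert-butyl (3S,4R,5R,11RS)-3-acetoxy-8-oxoeremophila-6,9-dien-12-oate, via Reformatsky reagent 16 (not isolated)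
Conditions: 15, Zn (TMSCl-activated), THF, 23 °C; then 14, Pd2(dba)3 (2 mol %), P(t-Bu)3 (8 mol %), THF, 23 °C
Reagents that add atoms: none
Why: Palladium-catalysed Negishi-type coupling of a zinc ester enolate with the α-iodoenone (ester α-vinylation) forms C7–C11; the roughly 1:1 C11 epimer mixture is irrelevant because C11 becomes sp2 in step 11.

Step 9
Reactants: 17 tert-butyl (3S,4R,5R,11RS)-3-acetoxy-8-oxoeremophila-6,9-dien-12-oate
Product: 18 (3S,4R,5R,11RS)-3-acetoxy-8-oxoeremophila-6,9-dien-12-oic acid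
Conditions: CF3CO2H/CH2Cl2 1:4, 0 °C, 2 h; toluene azeotrope
Reagents that add atoms: none
Why: Acidolysis of the tert-butyl ester (loss of isobutene); the secondary acetate and the dienone tolerate short cold exposure.

Step 10
Reactants: 19 (R)-2-methylbutanoic acid
Product: 20 3-chlorobenzoyl (2R)-2-methylbutanoyl peroxide
Conditions: mCPBA (buffer-washed, ≥95%, 1.0 equiv), DCC (1.05 equiv), Et2O/toluene 1:4, −15 → 0 °C; cold filtration, cold aq NaHCO3 wash, MgSO4; kept as a titrated toluene solution below −20 °C, never concentrated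
Reagents that add atoms: 3-chloroperoxybenzoic acid, OOC(=O)c1cccc(Cl)c1
Why: Carbodiimide-mediated coupling of a carboxylic acid with a peroxy acid (unsymmetrical diacyl peroxide synthesis), the O-acylisourea of 19 being attacked by the peroxy acid OOH under neutral cold conditions, so the α-stereocentre is retained and each partner supplies one acyl group.

Step 11
Reactants: 18 (3S,4R,5R,11RS)-3-acetoxy-8-oxoeremophila-6,9-dien-12-oic acid; 20 3-chlorobenzoyl (2R)-2-methylbutanoyl peroxide
Product: 24 (3S,4R,5R,11R)-3-acetoxy-11-{[(2R)-2-methylbutanoyl]oxy}-8-oxoeremophila-6,9-dien-12-oic acid, via acid chloride 21 (not isolated), via vinylketene 22 (not isolated), via mixed anhydride 23 (not isolated)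
Conditions: (COCl)2 (1.2 equiv), DMF (cat.), CH2Cl2, 0 → 23 °C, evaporate; Et3N (1.0 equiv), toluene, 0 °C, filter under Ar; (R)-benzotetramisole [(R)-2-phenyl-2,3-dihydroimidazo[2,1-b][1,3]benzothiazole] (10 mol %), 20 (1.3 equiv), toluene, −60 → −30 °C; H2O/THF, 0 °C
Reagents that add atoms: none
Why: Proposed new method: enantioselective Lewis-base-catalysed α-acyloxylation of a disubstituted vinylketene with an unsymmetrical diacyl peroxide, in which the isothiourea adds to 22 from the methyl side to give a (Z)-ammonium dienolate held coplanar by the 1,5-O···S contact, its α-carbon C11 attacks in an SN2 manner the peroxide oxygen on the 2-methylbutanoyl side (the attack that expels the better leaving group, 3-chlorobenzoate, whose acid is about one pKa unit stronger) on the face anti to the catalyst phenyl group (the model predicts 11R with the (R)-catalyst), the expelled 3-chlorobenzoate attacks the acylammonium to release 23 and the catalyst, and water then cleaves 23 at the unhindered aroyl carbonyl to free the acid; the closest known reaction types are the Lewis-base-catalysed asymmetric α-chlorination and α-amination of disubstituted ketenes and the polar α-benzoyloxylation of enamines and stabilised enolates by dibenzoyl peroxide.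

**Compound list**
1 | 4,4-dimethoxycyclohexa-2,5-dien-1-one | COC1(OC)C=CC(=O)C=C1 | starting material
2 | methylzinc (3R)-4,4-dimethoxy-3-methylcyclohexa-1,5-dien-1-olate | C[Zn]OC1=C[C@@H](C)C(OC)(OC)C=C1 | intermediate
3 | (5R)-4,4-dimethoxy-5-methylcyclohex-2-en-1-one | O=C1C=CC(OC)(OC)[C@H](C)C1 | intermediate
4 | lithium (3R)-4,4-dimethoxy-3-methylcyclohexa-1,5-dien-1-olate | [Li]OC1=C[C@@H](C)C(OC)(OC)C=C1 | intermediate
5 | (5R,6R)-4,4-dimethoxy-5,6-dimethylcyclohex-2-en-1-one (trans; some C6 epimer carried along) | O=C1C=CC(OC)(OC)[C@H](C)[C@H]1C | intermediate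
6 | (2R,3R)-4,4-dimethoxy-2,3-dimethylcyclohexan-1-one | O=C1CCC(OC)(OC)[C@H](C)[C@H]1C | intermediate
7 | but-3-en-2-one (methyl vinyl ketone) | CC(=O)C=C | starting material
8 | (2R,3R)-4,4-dimethoxy-2,3-dimethyl-2-(3-oxobutyl)cyclohexan-1-one | CC(=O)CC[C@@]1(C)C(=O)CCC(OC)(OC)[C@@H]1C | intermediate
9 | (4aR,5R)-6,6-dimethoxy-4a,5-dimethyl-4,4a,5,6,7,8-hexahydronaphthalen-2(3H)-one | C1C[C@@]2(C)C(=CC1=O)CCC(OC)(OC)[C@@H]2C | intermediate
10 | (4aR,5R)-4a,5-dimethyl-4,4a,7,8-tetrahydronaphthalene-2,6(3H,5H)-dione (eremophil-9-ene-3,8-dione) | C1C[C@@]2(C)C(=CC1=O)CCC(=O)[C@@H]2C | intermediate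
11 | lithium (1R,2S,8aR)-1,8a-dimethyl-6-oxo-1,2,3,4,6,7,8,8a-octahydronaphthalen-2-olate | C1C[C@@]2(C)C(=CC1=O)CC[C@H](O[Li])[C@@H]2C | intermediate
12 | (1R,2S,8aR)-1,8a-dimethyl-6-oxo-1,2,3,4,6,7,8,8a-octahydronaphthalen-2-yl acetate (3β-acetoxyeremophil-9-en-8-one) | C1C[C@@]2(C)C(=CC1=O)CC[C@H](OC(C)=O)[C@@H]2C | intermediate
13 | (1R,2S,8aR)-1,8a-dimethyl-6-oxo-1,2,3,4,6,8a-hexahydronaphthalen-2-yl acetate (3β-acetoxyeremophila-6,9-dien-8-one) | C1=C[C@@]2(C)C(=CC1=O)CC[C@H](OC(C)=O)[C@@H]2C | intermediate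
14 | (1R,2S,8aS)-7-iodo-1,8a-dimethyl-6-oxo-1,2,3,4,6,8a-hexahydronaphthalen-2-yl acetate (3β-acetoxy-7-iodoeremophila-6,9-dien-8-one) | IC1=C[C@@]2(C)C(=CC1=O)CC[C@H](OC(C)=O)[C@@H]2C | intermediate
15 | tert-butyl 2-bromopropanoate (racemic) | CC(Br)C(=O)OC(C)(C)C | starting material
16 | bromo[1-(tert-butoxy)-1-oxopropan-2-yl]zinc | CC([Zn]Br)C(=O)OC(C)(C)C | intermediate
17 | tert-butyl (3S,4R,5R,11RS)-3-acetoxy-8-oxoeremophila-6,9-dien-12-oate | CC(C(=O)OC(C)(C)C)C1=C[C@@]2(C)C(=CC1=O)CC[C@H](OC(C)=O)[C@@H]2C | intermediate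
18 | (3S,4R,5R,11RS)-3-acetoxy-8-oxoeremophila-6,9-dien-12-oic acid | CC(C(=O)O)C1=C[C@@]2(C)C(=CC1=O)CC[C@H](OC(C)=O)[C@@H]2C | intermediate
19 | (R)-2-methylbutanoic acid | CC[C@@H](C)C(=O)O | starting material
20 | 3-chlorobenzoyl (2R)-2-methylbutanoyl peroxide | CC[C@@H](C)C(=O)OOC(=O)c1cccc(Cl)c1 | intermediate
21 | (3S,4R,5R,11RS)-3-acetoxy-8-oxoeremophila-6,9-dien-12-oyl chloride | CC(C(Cl)=O)C1=C[C@@]2(C)C(=CC1=O)CC[C@H](OC(C)=O)[C@@H]2C | intermediate
22 | (3S,4R,5R)-3-acetoxy-8-oxoeremophila-6,9-dien-7-yl methyl ketene (C11=C12=O) | CC(=C=O)C1=C[C@@]2(C)C(=CC1=O)CC[C@H](OC(C)=O)[C@@H]2C | intermediate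
23 | mixed anhydride of acid 24 and 3-chlorobenzoic acid | CC[C@@H](C)C(=O)O[C@@](C)(C(=O)OC(=O)c1cccc(Cl)c1)C1=C[C@@]2(C)C(=CC1=O)CC[C@H](OC(C)=O)[C@@H]2C | intermediate
24 | (3S,4R,5R,11R)-3-acetoxy-11-{[(2R)-2-methylbutanoyl]oxy}-8-oxoeremophila-6,9-dien-12-oic acid | CC[C@@H](C)C(=O)O[C@@](C)(C(=O)O)C1=C[C@@]2(C)C(=CC1=O)CC[C@H](OC(C)=O)[C@@H]2C | target

**Step count and risks**
Total steps: 11. Longest linear sequence: 10 (steps 1–9 and 11); step 10 is a one-step side branch.

Most likely to fail: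

Step 11 (proposed new C–O bond formation). Failure modes are:
- transfer of the 3-chlorobenzoyloxy group instead of the 2-methylbutanoyloxy group (attack at the other peroxide oxygen);
- a carboxylate-catalysed racemic background reaction;
- N-acyloxylation or oxidation of the catalyst;
- carboxy-inversion or radical decomposition of the secondary-alkyl peroxide;
- ketene dimerisation;
- a facial sense opposite to the model (the (S)-catalyst is equally available; the 11-epimers are separable diastereomers).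

Fallback with known chemistry, setting out from 17 and coming back at 24: 17 is deprotonated with KN(SiMe3)2 (THF, −78 °C) to the potassium ester dienolate F1, which is hydroxylated at C11 with Davis' (+)-(camphorsulfonyl)oxaziridine (reagent control, antipode if needed; NH4Cl quench) to give tert-butyl (11R)-3β-acetoxy-11-hydroxy-8-oxoeremophila-6,9-dien-12-oate F2. Steglich acylation of the tertiary alcohol with 19 (DCC, DMAP, CH2Cl2, 40 °C) gives tert-butyl (11R)-3β-acetoxy-11-[(2R)-2-methylbutanoyloxy]-8-oxoeremophila-6,9-dien-12-oate F3, and CF3CO2H/CH2Cl2 at 0 °C releases 24.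

Step 8 (Pd coupling on the α-iodo dienone). Failure modes are reductive deiodination, 1,2-addition of the zinc enolate to the dienone, and β-hydride loss from the palladium enolate. Fallback, setting out from 12 and coming back at 17: commercial tert-butyl (S)-lactate is converted with Tf2O/2,6-lutidine (CH2Cl2, −40 °C) into tert-butyl (2S)-2-[(trifluoromethanesulfonyl)oxy]propanoate F4. Enone 12 is deprotonated with LiN(SiMe3)2 (THF, −78 °C; the acetate is not enolised) to the cross-conjugated lithium dienolate F5, which is alkylated at C7 by F4 (SN2) to give tert-butyl 3β-acetoxy-8-oxoeremophil-9-en-12-oate F6 as a C7/C11 epimer mixture. DDQ (dioxane, 100 °C) then dehydrogenates C6–C7 to give 17.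

Step 4 (Robinson annulation of a hindered 2,3-disubstituted ketone). Failure modes are Michael addition at the unhindered C6, enone polymerisation and modest facial selectivity. Fallback, setting out from 5 and coming back at 8: 5 is deprotonated with LiN(i-Pr)2 (THF, −78 °C) at its only enolisable carbon to the lithium dienolate F7, which adds to 3-(trimethylsilyl)but-3-en-2-one (Stork–Ganem acceptor) anti to the C5 methyl; NH4Cl quench gives (5R,6R)-4,4-dimethoxy-5,6-dimethyl-6-[3-oxo-2-(trimethylsilyl)butyl]cyclohex-2-en-1-one F8. Hydrogenation (H2, Pd/C, EtOAc) gives (2R,3R)-4,4-dimethoxy-2,3-dimethyl-2-[3-oxo-2-(trimethylsilyl)butyl]cyclohexan-1-one F9. Under the KOH/MeOH conditions of step 4 this loses silicon to give 8, which cyclises and is deketalised to 10 as before.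

**Further compounds**
F1 | step 11 | potassium ester dienolate of 17 | CC(=C(O[K])OC(C)(C)C)C1=C[C@@]2(C)C(=CC1=O)CC[C@H](OC(C)=O)[C@@H]2C
F2 | step 11 | tert-butyl (11R)-3β-acetoxy-11-hydroxy-8-oxoeremophila-6,9-dien-12-oate | O[C@@](C)(C(=O)OC(C)(C)C)C1=C[C@@]2(C)C(=CC1=O)CC[C@H](OC(C)=O)[C@@H]2C
F3 | step 11 | tert-butyl (11R)-3β-acetoxy-11-[(2R)-2-methylbutanoyloxy]-8-oxoeremophila-6,9-dien-12-oate | CC[C@@H](C)C(=O)O[C@@](C)(C(=O)OC(C)(C)C)C1=C[C@@]2(C)C(=CC1=O)CC[C@H](OC(C)=O)[C@@H]2C
F4 | step 8 | tert-butyl (2S)-2-[(trifluoromethanesulfonyl)oxy]propanoate | C[C@H](OS(=O)(=O)C(F)(F)F)C(=O)OC(C)(C)C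
F5 | step 8 | lithium cross-conjugated dienolate of 12 | C=1C[C@@]2(C)C(=CC=1O[Li])CC[C@H](OC(C)=O)[C@@H]2C
F6 | step 8 | tert-butyl 3β-acetoxy-8-oxoeremophil-9-en-12-oate (C7/C11 epimer mixture) | CC(C(=O)OC(C)(C)C)C1C[C@@]2(C)C(=CC1=O)CC[C@H](OC(C)=O)[C@@H]2C
F7 | step 4 | lithium (3R)-4,4-dimethoxy-2,3-dimethylcyclohexa-1,5-dien-1-olate | [Li]OC1=C(C)[C@@H](C)C(OC)(OC)C=C1
F8 | step 4 | (5R,6R)-4,4-dimethoxy-5,6-dimethyl-6-[3-oxo-2-(trimethylsilyl)butyl]cyclohex-2-en-1-one | CC(=O)C(C[C@@]1(C)C(=O)C=CC(OC)(OC)[C@@H]1C)[Si](C)(C)C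
F9 | step 4 | (2R,3R)-4,4-dimethoxy-2,3-dimethyl-2-[3-oxo-2-(trimethylsilyl)butyl]cyclohexan-1-one | CC(=O)C(C[C@@]1(C)C(=O)CCC(OC)(OC)[C@@H]1C)[Si](C)(C)C
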